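The readings are calculated with constants of no real substance, and the scatter is random.

The constants I need here are not rate constants but a ratio and a cost in L, and both can be read from the earlier runs.

| flask | D | L | G | remark | time |
|---|---|---|---|---|---|
| north-west | 20 mM | 28 mM | 2 mM | run made earlier |  |
| north | 20 mM | 42 mM | 2 mM | run made earlier |  |
| Tuesday's | 20 mM | 20.0 mM | 2.00 mM |  | 3.0 h |
| Wednesday's | 20 mM | 30.0 mM | 2.00 mM |  | 3.0 h |

- north-west (time / h: D / %, Q / %): 0.417: 37.5, 37.3; 1.00: 29.4, 53.7; 2.00: 24.4, 60.9; 3.00: 22.3, 64.0
- north (time / h: D / %, Q / %): 0.417: 27.8, 53.4; 1.00: 17.0, 71.7; 2.00: 10.6, 83.8; 3.00: 7.2, 88.6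

(readings scatter by 0.5 percentage points)

1. part of the D that has reacted at the end, Tuesday's
2. part of the D that has reacted at the end, Wednesday's
3. what raising the concentration of L from its lowest to its highest value here does to the part of the D that has reacted (changes below 5 percentage points count as none) (it falls / no change / it rises)

I take the gap between D + Q and the whole charge as E. At the last reading, D is 0.619 of what is not Q in the north-west run and 0.632 in the north run, so I hold that share at 0.619.

If G takes one L each and the Z from each Q takes another L into X, then each Q costs two L. At that price the charge pays for an amount of Q, as a part of the D charged, equal to cL minus cG, divided by two and by cD. For the north-west run that gives 65.0%, and its last reading is 64.0%.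

By my own reckoning, Tuesday's charge pays for 45.0% Q and Wednesday's for 70.0%. The reacted parts are then 65.9% and 81.4%. This reacted part, one minus the share times what is not Q, is what I call the L-reach.

The forecast integrates a rate on the grounds that “each Q costs two L”. It gives 65.5% for Tuesday's and 80% for Wednesday's, the latter below my figure, and on the trend it says it rises.

The flasks give 65.3% and 79.8%, and the answer to the trend is it rises, by 14 percentage points.

    D + L → Z + Q (k = 1.72 /M/min)
    L + G → J (k = 93.2 /M/min)
    D ⇌ E (K = 0.577, k = 0.101 /min)
    L + Z ⇌ X, settled at all times (K = 98700 /M)

The gap between the two flasks comes mainly from the L charged: given Tuesday's L, Wednesday's flask goes from 79.8% to 65.3%. Tuesday's flask ends at 65.3% against an L-reach of 65.9%, with 1.3% of its L still free, so L is its limiting reagent. The neighbour charged with 50 mM of D, at Tuesday's L and G, has an L-reach of 49.2%, and after 3.00 h it stands at 48.8%.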